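3 concentrations are asked of the flask, and the reckoning here goes through the target.

in all of them: solid substrate 0.48 M
- midnight: catalyst 2.4 mM (in portions, 4); run made earlier; portions every 1.0 min
- dawn: catalyst 3.6 mM (in portions, 4); run made earlier; portions every 1.0 min
- flask: catalyst 4.8 mM (in portions, 4); the portions of catalyst follow each other after 1.0 min, the first at the start; time 6.0 min

| run | time / min | target / % | side product / % | solid substrate / % |
|---|---|---|---|---|
| midnight | 0.833 | 0 | 0.2 | 91.8 |
| midnight | 2.00 | 1.2 | 0.2 | 82.1 |
| midnight | 2.50 | 2.1 | 0.7 | 78.4 |
| midnight | 4.00 | 5.5 | 0.5 | 68.1 |
| dawn | 0.250 | 0 | 0 | 97.4 |
| dawn | 0.667 | 0 | 0.4 | 92.7 |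
| dawn | 1.50 | 1.4 | 0.1 | 85.7 |
| dawn | 4.00 | 9.2 | 0.6 | 68.0 |

(scatter of a reading: 0.5 percentage points)

- a species is counted by the solid substrate in it: one side product counts as two
- given per volume of solution although it is solid: solid substrate
- what was read earlier has a scatter of 0.5 percentage points, one standard deviation
- what may be going on: solid substrate <-> starting material; starting material + catalyst -> catalyst + target; starting material + target -> side product
- at the start none of the solid substrate is in solution

* concentration of target at 6.0 min, in M
* concentration of side product at 6.0 min, in M
* concentration of solid substrate at 6.0 min, in M

Dissolved starting material is what the balance leaves once solid, target and side product are taken away. Over the last two readings of the midnight run it averages 22.4%, and the target gains 3.4 percentage points over 0.198 M·s of catalyst and time, portions counted as they went in. In the dawn run the last two readings, which stand at 1.50 min and 4.00 min, give 17.5%, 7.8 points and 0.432 M·s.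

Pooled gain over pooled product of catalyst, time and dissolved material reads as the turnover constant 56.1 M⁻¹ min⁻¹. At fixed catalyst this makes the step pseudo-first-order in dissolved material.

For the flask at 4.00 min, scaling the dawn target by catalyst gives 12.3%. With the whole charge and 22.2% dissolved, the following minutes add 12 points. The weak link is the scaled start, since the midnight run gives 11.0% instead. Taking the mean of both, this reckoning commits to 0.113 M of target.

The forecast, “roughly first order in catalyst”, gives less target than this reckoning: 0.105 M, with 0.0058 M of side product and 0.269 M of solid.

The flask gives 0.105 M, 0.00579 M and 0.256 M, and the forecast stands within its margins.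

    solid substrate ⇌ starting material, rate k1*(cs1 - [starting material]) while solid is left; crystals form when [starting material] > cs1 (solubility = 0.280 M, k = 0.188 min⁻¹)
    starting material + catalyst → catalyst + target (k = 55.7 M⁻¹ min⁻¹)
    starting material + target → side product (k = 0.254 M⁻¹ min⁻¹)

At 6.0 min the flask still holds 53.3% as solid, and target is made 10.0 times faster than it is used up. From 3.00 min to 6.0 min the turnover constant, with the mean dissolved level of 21.3%, gives 17 points; the flask makes 17 points of target, what went on into side product counted in. Left until 15 min, the neighbouring flask reaches 63.2% of target and 22.8% of side product; with one side product counted as two, it has made 51 points of target since 6.0 min. Over those minutes the same product asks a mean dissolved level of 21.2%, and that flask's starting material stands at 22.4% at 6.00 min and 14.1% at 15.0 min.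

The numbers in the tables are calculated for an exercise; scatter was added.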